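All runs are calculated for substances that don't exist; the scatter is artificial.

- Amounts first: at 3.00 min in delta, E, G and X together hold 35.7% of the E charged, and the rest, 0.206 M, is taken here as dissolved, unreacted E, written Q; epsilon at 2.50 min gives 0.212 M, so [Q] sits near that level while solid is left.

| flask | E | D | J | temperature | remark | time |
|---|---|---|---|---|---|---|
| delta | 0.32 M | 0.86 M | 0.336 M (in portions, 2) | 80 °C | run made earlier; portions every 2.5 min |  |
| epsilon | 0.32 M | 0.29 M | 0.336 M (in portions, 2) | 80 °C | run made earlier; portions every 2.5 min |  |
| larch | 0.32 M | 0.576 M | 0.336 M (in portions, 2) | 80 °C | the portions of J follow each other after 2.5 min, the first at the start | 12 min |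
| ash | 0.32 M | 0.576 M | 0.336 M (in portions, 2) | 50 °C | the portions of J follow each other after 10 min, the first at the start | 12 min |
| alder | 0.32 M | 0.576 M | 0.120 M (in portions, 2) | 65 °C | the portions of J follow each other after 2.5 min, the first at the start | 12 min |
| oak | 0.10 M | 0.576 M | 0.336 M (in portions, 2) | 60 °C | the portions of J follow each other after 2.5 min, the first at the start | 12 min |
| cedar | 0.32 M | 0.576 M | 0.250 M (in portions, 2) | 80 °C | the portions of J follow each other after 5.0 min, the first at the start | 12 min |

| run | time / min | G / % | X / % | E / % |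
|---|---|---|---|---|
| delta | 0.500 | 2.3 | 0.5 | 53.7 |
| delta | 1.33 | 6.9 | 0 | 30.1 |
| delta | 3.00 | 16.1 | 2.1 | 17.5 |
| delta | 8.00 | 16.6 | 15.3 | 0.3 |
| epsilon | 0.833 | 5.9 | 0.1 | 39.9 |
| epsilon | 2.50 | 16.8 | 0.8 | 16.1 |
| epsilon | 5.00 | 39.2 | 6.9 | 0 |
| epsilon | 8.00 | 40.6 | 15.6 | 0.1 |

(scatter of a reading: 0.3 percentage points)

* ranking by amount of G, in percent of the E charged, from high to low, at 12 min (larch / ash / alder / oak / cedar)
* the amount of G, in percent of the E charged of the flask you put first, at 12 min
* the amount of G, in percent of the E charged of the flask you put last, at 12 min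

- solid, in amounts per volume of the solution: E
- at the start none of E is in solution
- what has only dissolved of E counts as not reacted
- the earlier runs do not show what temperature does; that part of a forecast is a guess

- Setting D: the reckoning here has J taken by Q towards G and X, or lost to D, each step first order in J, so G + X counts the J captured. Raising [D] from 0.29 M to 0.86 M should cut the capture, and at 8.00 min it does: delta holds 0.102 M, less than the 0.180 M of epsilon.
- Taking J as spent by then, captured over lost, times [D]/[Q], gives 1.82 in delta and 1.57 in epsilon. Their mean is S = 1.70, the selectivity factor: J taken by Q per J taken by D at equal concentrations.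
- Setting J: with [Q] held by solid, the captured share of J is S[Q]/(S[Q] + [D]) = 37.8% at 0.576 M. Once J is spent, this share reckons G + X at 39.7% in larch, 29.5% in cedar and 14.2% in alder.
- Setting the interval: the share holds no [J], so spacing matters through the time left. Ash, whose second portion comes at 10 min, is counted on its first portion, 19.8%.
- Setting E: the charge of oak is below the dissolved level, so no solid refills Q. With S[Q] below [D], and [D] taken as charged, Q in oak is reckoned to decay with J spent, leaving the fraction exp(−S·spent/[D]). Spending the whole charge of J gives G + X = 62.9% in oak, above larch.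
- Setting temperature: the runs are silent on it, so S is kept at its reading and the figures for ash, alder and oak are a guess.
- G stands below each of these by X, and the reckoning here commits to oak, larch, cedar, ash, alder.
- The forecast gives oak > cedar > larch > alder > ash, with 30% first and 14% last, holding for oak that “large J excess at low temperature favours G”, and it differs from the reckoning here by putting cedar above larch and alder above ash.
- The flasks give oak > larch > cedar > ash > alder, with 37.4% of G in oak and 11.4% in alder.

    Q + J → G (k = 0.0230 M⁻¹ s⁻¹, Ea = 73.0 kJ mol⁻¹)
    J + D → Z (k = 0.0127 M⁻¹ s⁻¹, Ea = 62.0 kJ mol⁻¹)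
    G + Z → X (k = 0.0188 M⁻¹ s⁻¹, Ea = 83.0 kJ mol⁻¹)
    2 Z → L (k = 0.00777 M⁻¹ s⁻¹, Ea = 69.0 kJ mol⁻¹)
    E ⇌ Q, rate k5*(cs5 - [Q]) while solid is left; crystals form when [Q] > cs5 (solubility = 0.220 M, k = 0.0360 s⁻¹)
    (constants at 80 °C)

- In oak at 12.0 min, Q holds 55.1% of the E charged and D 66.0% of its charge, so [D]/(S[Q]) comes to 4.06, against 4.8 for the rate of J going to Z over that of J going to G. Counting the J spent, exp(−S·spent/[D]) leaves 49.1% as Q in oak against 55.1%, and in the neighbour of oak charged with 0.84 M of J, where 43% of J remains, it leaves 24.3% against 18.4%.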